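**Plan**
1. Retrosynthetic cuts, in order: C2–C1′ (ring C to ring B), C8–C1″ (ring A to the side chain), and C2″–C(CH3)2OH inside the side chain. C1″ is the benzylic CH2 and C2″ is the side-chain stereocentre.
2. Enabling feature: C1′ lies ortho, ortho and para to O2′, O6′ and O4′. Ring B is therefore the tris-enol of cyclohexane-1,3,5-trione, and its tris(TMS) ether has three equivalent nucleophilic CH carbons. At the chromone level ring C holds O1–C2=C3–C4=O, and silylation of O4 turns it into an aromatic 1-benzopyrylium ion that is open to attack only at C2.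
3. Forward order: rings A and C are bought together as 5,7-dihydroxychromone, which is silylated and iodinated at C8. The side chain (five steps) is joined by Negishi coupling, and ring B is joined last.
4. Helpers: the C2=C3 unsaturation, the O4 silyl group and all seven silyl groups are removed in one fluoride step.
5. Stereochemistry: C2″ comes from an Evans auxiliary (titanium aldol with acetone). C2 comes from a chiral anion-binding catalyst on the benzopyrylium triflate ion pair. Because C2″ is fixed, the C2 epimers are diastereomers and can be separated.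

Key step: step 10

Assumption: the sense of induction of the anion-binding catalyst on this cation cannot be predicted with certainty; the antipode meant in step 10 is the one that leaves the Re face of C2 open, and both antipodes are equally accessible from (R,R)- or (S,S)-cyclohexane-1,2-diamine.

**Step 1**
Reactants: 1 5-methylhex-4-enoic acid; 2 4-benzyl-1,3-oxazolidin-2-one (one enantiomer, that which gives 7 in step 2)
Product: 4 4-benzyl-3-(5-methylhex-4-enoyl)-1,3-oxazolidin-2-one, via mixed pivalic anhydride 3 (not isolated)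
Conditions: PivCl, Et3N, THF, −20 °C; then 2, LiCl, −20 °C → rt
Reagents that add atoms: none
Why: Mixed-anhydride N-acylation of an Evans oxazolidinone, in which the nucleophile attacks the less hindered acyl carbon of 3 and no stereocentre is touched.

**Step 2**
Reactants: 4 imide; 5 acetone
Product: 7 4-benzyl-3-[(2S)-2-(2-hydroxypropan-2-yl)-5-methylhex-4-enoyl]-1,3-oxazolidin-2-one, via chlorotitanium (Z)-enolate 6 (not isolated)
Conditions: TiCl4, i-Pr2NEt, NMP, CH2Cl2, 0 °C; 5 (excess), −78 → 0 °C; aq. NH4Cl
Reagents that add atoms: none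
Why: Evans-type titanium aldol addition in which soft enolization gives the (Z)-enolate, NMP saturates titanium so that the non-chelated Zimmerman–Traxler arrangement ("Evans-syn" facial sense) should apply, acetone is taken up on the face remote from the benzyl group, which with an auxiliary of the required handedness sets the α-carbon as (S) (this becomes (R) at C2″ of the target through CIP priority changes only), and the strong Ti–O bond of the aldolate holds back retro-aldol as in titanium-mediated additions to ketones.

**Step 3**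
Reactants: 7 aldol adduct
Product: 8 (2R)-2-(2-hydroxypropan-2-yl)-5-methylhex-4-en-1-ol
Conditions: LiBH4, MeOH (1 equiv), THF, 0 °C
Reagents that add atoms: none
Why: Hydroxyl-assisted reductive cleavage of an N-acyloxazolidinone gives the primary alcohol faster than the α-centre can epimerize, leaves the alkene alone and returns the auxiliary.

**Step 4**
Reactants: 8 diol
Product: 9 (3S)-3-(iodomethyl)-2,6-dimethylhept-5-en-2-ol
Conditions: I2, PPh3, imidazole, CH2Cl2, 0 °C
Reagents that add atoms: iodine, II
Why: Appel-type (Garegg–Samuelsson) iodination displaces only the primary hydroxyl, the tertiary one being too hindered for SN2, and the stereocentre keeps its geometry (the descriptor changes through CIP priorities only).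

**Step 5**
Reactants: 9 iodo alcohol
Product: 10 triethyl{[(3S)-3-(iodomethyl)-2,6-dimethylhept-5-en-2-yl]oxy}silane
Conditions: TESOTf, 2,6-lutidine, CH2Cl2, −78 → 0 °C
Reagents that add atoms: triethylsilyl triflate, CC[Si](CC)(CC)OS(=O)(=O)C(F)(F)F
Why: Silyl triflate/lutidine silylation of a hindered tertiary alcohol removes the acidic proton before organozinc formation and masks the alcohol for step 10.

**Step 6**
Reactants: 11 5,7-dihydroxy-4H-chromen-4-one
Product: 12 5,7-bis(tert-butyldimethylsilyloxy)-4H-chromen-4-one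
Conditions: TBSOTf (2.5 equiv), 2,6-lutidine, CH2Cl2, 0 °C → rt; aq. NaHCO3
Reagents that add atoms: tert-butyldimethylsilyl triflate, CC(C)(C)[Si](C)(C)OS(=O)(=O)C(F)(F)F
Why: The silyl triflate is strong enough to silylate the chelated 5-OH, which resists TBSCl, and any transient silylation of O4 reverts on aqueous work-up.

**Step 7**
Reactants: 12 bis-silyl chromone
Product: 13 5,7-bis(tert-butyldimethylsilyloxy)-8-iodo-4H-chromen-4-one
Conditions: NIS, TFA (cat.), MeCN, 0 °C → rt, dark
Reagents that add atoms: N-iodosuccinimide, O=C1CCC(=O)N1I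
Why: Electrophilic aromatic iodination of 5,7-di-O-substituted chromones and flavones goes to C8, and here C6 is additionally shielded by two flanking OTBS groups while C8 has only one OTBS and the ring oxygen next to it.

**Step 8**
Reactants: 10 alkyl iodide; 13 aryl iodide
Product: 15 5,7-bis(tert-butyldimethylsilyloxy)-8-{(2R)-5-methyl-2-[2-(triethylsilyloxy)propan-2-yl]hex-4-enyl}-4H-chromen-4-one, via alkylzinc iodide 14 (not isolated)
Conditions: 10, Zn dust, LiCl, THF, 40 °C; then 13, Pd(OAc)2 (cat.), SPhos (cat.), THF, rt → 40 °C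
Reagents that add atoms: none
Why: Negishi sp3–sp2 coupling in which zinc inserts into the primary C–I bond, Pd/SPhos joins β-branched primary alkylzinc iodides to hindered aryl iodides, the mild organozinc adds neither to the chromone nor to the silyl ethers, and the stereocentre β to zinc is not involved.

**Step 9**
Reactants: 16 phloroglucinol (anhydrous)
Product: 17 1,3,5-tris(trimethylsilyloxy)benzene
Conditions: HMDS, (NH4)2SO4 (cat.), reflux; distillation
Reagents that add atoms: hexamethyldisilazane, C[Si](C)(C)N[Si](C)(C)C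
Why: Silylation of phenols with HMDS is driven by loss of ammonia and gives the toluene-soluble tris(enol silane) form of ring B.

**Step 10**
Reactants: 15 chromone; 17 tris(trimethylsilyloxy)benzene
Product: 19 (2S)-4,5,7-tris(tert-butyldimethylsilyloxy)-8-{(2R)-5-methyl-2-[2-(triethylsilyloxy)propan-2-yl]hex-4-enyl}-2-[2,4,6-tris(trimethylsilyloxy)phenyl]-2H-chromene, via 4-siloxybenzopyrylium triflate 18 (not isolated)
Conditions: TBSOTf (1.2 equiv), 2,4,6-collidine (1.3 equiv), PhMe, rt; then chiral cyclohexane-1,2-diamine-derived tetrakis(1,2,3-triazole) anion-binding catalyst (10 mol %), 17 (2 equiv), −60 → −30 °C; aq. NaHCO3; short pad of Et3N-deactivated SiO2, used at once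
Reagents that add atoms: tert-butyldimethylsilyl triflate, CC(C)(C)[Si](C)(C)OS(=O)(=O)C(F)(F)F
Why: Proposed new method: TBSOTf silylates O4 of 15 and turns the vinylogous ester O1–C2=C3–C4=O of ring C into the aromatic benzopyrylium triflate 18, in which C4 is blocked and C2 is the only open electrophilic carbon; one of the three equivalent CH carbons of 17, each the terminus of three enol silanes, attacks C2 in a Mukaiyama–Michael sense, and loss of the ring proton to collidine (directly, or after loss of Me3Si+, dienone–phenol tautomerization and resilylation) restores ring B and leaves the C3=C4 enol silane 19. The closest known reaction type is the addition of silyl ketene acetals and enol silanes to 4-siloxybenzopyrylium triflates made from chromones, also known in enantioselective form under hydrogen-bond-donor anion-binding catalysis; the new element is the tris(siloxy)arene as π-nucleophile, which is weaker than a ketene acetal but comparable to 1,3,5-trimethoxybenzene, an arene that captures stabilized carbenium and pyrylium-type ions, hence the higher temperature window. No ring is closed: ring C passes from chromone through pyrylium to 2H-chromene. The new stereocentre C2 is controlled by the catalyst, which binds the triflate and holds it as a chiral contact ion pair over one face of the flat cation so that 17 enters on the Re face of C2 to give (2S); the remote C2″ centre should have no influence, but it makes the C2 epimers diastereomers, so a shortfall in selectivity can be removed by chromatography. The step needs C2 over C4 attack (C4 carries OSi), C- over O-attack (every oxygen of 17 is silylated), mono- over polyarylation (17 in excess) and survival of the acid-labile side chain (collidine takes up the only proton set free, the tertiary alcohol is a TES ether, and the prenyl alkene could reach C2 only through an eight-membered ring).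

**Step 11**
Reactants: 19 per-silylated 2H-chromene
Product: 20 (2S)-5,7-dihydroxy-8-[(2R)-2-(2-hydroxypropan-2-yl)-5-methylhex-4-enyl]-2-(2,4,6-trihydroxyphenyl)-2,3-dihydro-4H-chromen-4-one (target)
Conditions: Et3N·3HF (excess), MeCN–THF, 0 °C → rt; pH 5–6 buffer work-up
Reagents that add atoms: none
Why: Fluoride-driven global desilylation under weakly acidic buffered conditions cleaves all seven Si–O bonds and protonates the enol at C3 to give the C4 ketone, with no base present to open ring C by retro-oxa-Michael reaction (epimerization at C2) and no strong acid to cyclize or dehydrate the tertiary alcohol/prenyl pair.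

**Compound list**
1 | 5-methylhex-4-enoic acid | CC(C)=CCCC(=O)O | starting material
2 | 4-benzyl-1,3-oxazolidin-2-one (one enantiomer; auxiliary stereochemistry not shown in 2, 4, 6 and 7) | O=C1NC(Cc2ccccc2)CO1 | starting material
3 | 5-methylhex-4-enoic pivalic anhydride | CC(C)=CCCC(=O)OC(=O)C(C)(C)C | intermediate
4 | 4-benzyl-3-(5-methylhex-4-enoyl)-1,3-oxazolidin-2-one | CC(C)=CCCC(=O)N1C(=O)OCC1Cc1ccccc1 | intermediate
5 | acetone | CC(C)=O | starting material
6 | trichlorotitanium (Z)-enolate of 4 | CC(C)=CC/C=C(\O[Ti](Cl)(Cl)Cl)N1C(=O)OCC1Cc1ccccc1 | intermediate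
7 | 4-benzyl-3-[(2S)-2-(2-hydroxypropan-2-yl)-5-methylhex-4-enoyl]-1,3-oxazolidin-2-one | CC(C)=CC[C@H](C(=O)N1C(=O)OCC1Cc1ccccc1)C(C)(C)O | intermediate
8 | (2R)-2-(2-hydroxypropan-2-yl)-5-methylhex-4-en-1-ol | CC(C)=CC[C@H](CO)C(C)(C)O | intermediate
9 | (3S)-3-(iodomethyl)-2,6-dimethylhept-5-en-2-ol | CC(C)=CC[C@H](CI)C(C)(C)O | intermediate
10 | triethyl{[(3S)-3-(iodomethyl)-2,6-dimethylhept-5-en-2-yl]oxy}silane | CC(C)=CC[C@H](CI)C(C)(C)O[Si](CC)(CC)CC | intermediate
11 | 5,7-dihydroxy-4H-chromen-4-one | Oc1cc(O)c2c(c1)occc2=O | starting material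
12 | 5,7-bis(tert-butyldimethylsilyloxy)-4H-chromen-4-one | CC(C)(C)[Si](C)(C)Oc1cc(O[Si](C)(C)C(C)(C)C)c2c(c1)occc2=O | intermediate
13 | 5,7-bis(tert-butyldimethylsilyloxy)-8-iodo-4H-chromen-4-one | CC(C)(C)[Si](C)(C)Oc1cc(O[Si](C)(C)C(C)(C)C)c2c(c1I)occc2=O | intermediate
14 | {(2S)-5-methyl-2-[2-(triethylsilyloxy)propan-2-yl]hex-4-enyl}zinc iodide | CC(C)=CC[C@H](C[Zn]I)C(C)(C)O[Si](CC)(CC)CC | intermediate
15 | 5,7-bis(TBSO)-8-{(2R)-5-methyl-2-[2-(triethylsilyloxy)propan-2-yl]hex-4-enyl}-4H-chromen-4-one | CC(C)=CC[C@H](Cc1c(O[Si](C)(C)C(C)(C)C)cc(O[Si](C)(C)C(C)(C)C)c2c1occc2=O)C(C)(C)O[Si](CC)(CC)CC | intermediate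
16 | phloroglucinol | Oc1cc(O)cc(O)c1 | starting material
17 | 1,3,5-tris(trimethylsilyloxy)benzene | C[Si](C)(C)Oc1cc(O[Si](C)(C)C)cc(O[Si](C)(C)C)c1 | intermediate
18 | 4,5,7-tris(TBSO)-8-{(2R)-5-methyl-2-[2-(triethylsilyloxy)propan-2-yl]hex-4-enyl}-1-benzopyrylium triflate | CC(C)=CC[C@H](Cc1c(O[Si](C)(C)C(C)(C)C)cc(O[Si](C)(C)C(C)(C)C)c2c(O[Si](C)(C)C(C)(C)C)cc[o+]c12)C(C)(C)O[Si](CC)(CC)CC.[O-]S(=O)(=O)C(F)(F)F | intermediate
19 | (2S)-4,5,7-tris(TBSO)-8-{(2R)-5-methyl-2-[2-(triethylsilyloxy)propan-2-yl]hex-4-enyl}-2-[2,4,6-tris(trimethylsilyloxy)phenyl]-2H-chromene | CC(C)=CC[C@H](Cc1c(O[Si](C)(C)C(C)(C)C)cc(O[Si](C)(C)C(C)(C)C)c2c1O[C@H](c1c(O[Si](C)(C)C)cc(O[Si](C)(C)C)cc1O[Si](C)(C)C)C=C2O[Si](C)(C)C(C)(C)C)C(C)(C)O[Si](CC)(CC)CC | intermediate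
20 | (2S)-5,7-dihydroxy-8-[(2R)-2-(2-hydroxypropan-2-yl)-5-methylhex-4-enyl]-2-(2,4,6-trihydroxyphenyl)-2,3-dihydro-4H-chromen-4-one | CC(C)=CC[C@H](Cc1c(O)cc(O)c2c1O[C@H](c1c(O)cc(O)cc1O)CC2=O)C(C)(C)O | target

**Step count**
Total steps: 11. Longest linear sequence: 8 (steps 1, 2, 3, 4, 5, 8, 10, 11).

**Steps most likely to fail**

1. Step 10.
   - Risk: capture of the donor-stabilized cation by the weak arene nucleophile may be too slow. Crowding between the silyl groups on O4 and O5 may hinder cation formation. An uncatalysed ion-pair pathway may erode facial selectivity.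
   - Fallback, known chemistry only, from 15 and 16 and back at 20. Compound 16 is converted with MOMCl/i-Pr2NEt into 1,3,5-tris(methoxymethoxy)benzene F1. Directed ortho-metalation with n-BuLi between two OMOM groups gives [2,4,6-tris(methoxymethoxy)phenyl]lithium F2. CuI turns this into the lithium diarylcuprate F3.
   - TMSCl-accelerated conjugate addition of F3 to 15 gives the trimethylsilyl enol ether F4 as a pair of C2 epimers. Mild hydrolysis gives the (2S)-flavanone F5 and the (2R)-flavanone F6. These are diastereomers because of C2″ and are separated by chromatography. F6 can be re-equilibrated at C2 with a weak base (reversible retro-oxa-Michael ring opening) and separated again.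
   - Et3N·3HF converts F5 into the desilylated tris-MOM flavanone F7. NaHSO4 on silica then removes the phenolic MOM groups to give 20.

2. Step 2.
   - Risk: the addition may reverse (retro-aldol of the tertiary aldolate). Leakage through a chelated transition state may lower or invert the facial selectivity.
   - Fallback from imide F12 (made from 1 and (4S)-4-benzyl-1,3-oxazolidin-2-one under the conditions of step 1), back at 8, by alkylation instead of aldol addition. Its titanium enolate F13 is alkylated with benzyl chloromethyl ether through the chelated enolate, whose facial sense is firmly established. This gives (4S)-4-benzyl-3-[(2R)-2-(benzyloxymethyl)-5-methylhex-4-enoyl]-1,3-oxazolidin-2-one F8.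
   - The (4S)-auxiliary serves in this alkylation because the (2R) centre of F8 is the one that leads to 8 once the carbonyl carbon and the newly attached carbon exchange the roles they have in the aldol route.
   - MeOMgBr/MeOH gives methyl (2R)-2-(benzyloxymethyl)-5-methylhex-4-enoate F9. Excess MeMgBr gives (3R)-3-(benzyloxymethyl)-2,6-dimethylhept-5-en-2-ol F10. Lithium naphthalenide removes the benzyl group without touching the alkene and gives 8.

3. Step 8.
   - Risk: oxidative addition and transmetalation may be slow at the di-ortho-substituted C8–I bond. The alkylzinc may undergo protodemetalation, and 13 may undergo hydrodeiodination.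
   - Fallback from 13 and 10, back at 15, with the polarity reversed. Zinc/LiCl insertion into 13 gives [5,7-bis(tert-butyldimethylsilyloxy)-4-oxo-4H-chromen-8-yl]zinc iodide F11. This is coupled with unchanged 10 under cobalt catalysis (CoCl2·2LiCl, TMEDA), the known arylzinc–primary alkyl iodide cross-coupling. The transient primary radical is of the 4-pentenyl type, does not cyclize readily, and leaves C2″ untouched.

**Further compounds**
F1 | step 10 | 1,3,5-tris(methoxymethoxy)benzene | COCOc1cc(OCOC)cc(OCOC)c1
F2 | step 10 | [2,4,6-tris(methoxymethoxy)phenyl]lithium | [Li]c1c(OCOC)cc(OCOC)cc1OCOC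
F3 | step 10 | lithium bis[2,4,6-tris(methoxymethoxy)phenyl]cuprate | [Li+].COCOc1cc(OCOC)c([Cu-]c2c(OCOC)cc(OCOC)cc2OCOC)c(OCOC)c1
F4 | step 10 | 4-trimethylsilyloxy-2H-chromene adduct, both C2 epimers | CC(C)=CC[C@H](Cc1c(O[Si](C)(C)C(C)(C)C)cc(O[Si](C)(C)C(C)(C)C)c2c1OC(c1c(OCOC)cc(OCOC)cc1OCOC)C=C2O[Si](C)(C)C)C(C)(C)O[Si](CC)(CC)CC
F5 | step 10 | (2S)-5,7-bis(TBSO)-8-{(2R)-side chain OTES}-2-[2,4,6-tris(methoxymethoxy)phenyl]chroman-4-one | CC(C)=CC[C@H](Cc1c(O[Si](C)(C)C(C)(C)C)cc(O[Si](C)(C)C(C)(C)C)c2c1O[C@H](c1c(OCOC)cc(OCOC)cc1OCOC)CC2=O)C(C)(C)O[Si](CC)(CC)CC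
F6 | step 10 | (2R)-epimer of F5 | CC(C)=CC[C@H](Cc1c(O[Si](C)(C)C(C)(C)C)cc(O[Si](C)(C)C(C)(C)C)c2c1O[C@@H](c1c(OCOC)cc(OCOC)cc1OCOC)CC2=O)C(C)(C)O[Si](CC)(CC)CC
F7 | step 10 | (2S)-5,7-dihydroxy-8-[(2R)-2-(2-hydroxypropan-2-yl)-5-methylhex-4-enyl]-2-[2,4,6-tris(methoxymethoxy)phenyl]chroman-4-one | CC(C)=CC[C@H](Cc1c(O)cc(O)c2c1O[C@H](c1c(OCOC)cc(OCOC)cc1OCOC)CC2=O)C(C)(C)O
F8 | step 2 | (4S)-4-benzyl-3-[(2R)-2-(benzyloxymethyl)-5-methylhex-4-enoyl]-1,3-oxazolidin-2-one | CC(C)=CC[C@H](COCc1ccccc1)C(=O)N1C(=O)OC[C@@H]1Cc1ccccc1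
F9 | step 2 | methyl (2R)-2-(benzyloxymethyl)-5-methylhex-4-enoate | CC(C)=CC[C@H](COCc1ccccc1)C(=O)OC
F10 | step 2 | (3R)-3-(benzyloxymethyl)-2,6-dimethylhept-5-en-2-ol | CC(C)=CC[C@H](COCc1ccccc1)C(C)(C)O
F11 | step 8 | [5,7-bis(tert-butyldimethylsilyloxy)-4-oxo-4H-chromen-8-yl]zinc iodide | I[Zn]c1c(O[Si](C)(C)C(C)(C)C)cc(O[Si](C)(C)C(C)(C)C)c2c1occc2=O
F12 | step 2 | (4S)-4-benzyl-3-(5-methylhex-4-enoyl)-1,3-oxazolidin-2-one | CC(C)=CCCC(=O)N1C(=O)OC[C@@H]1Cc1ccccc1
F13 | step 2 | trichlorotitanium (Z)-enolate of F12 | CC(C)=CC/C=C(\O[Ti](Cl)(Cl)Cl)N1C(=O)OC[C@@H]1Cc1ccccc1
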